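**Retrosynthetic overview**
- The strategy rests on the A ring: oxygens para to each other at C5 (OH) and C8 (OMe), a further OMe at C7, O1 on C8a and the C4 carbonyl on C4a. This is the substitution pattern of 3-methoxy-p-benzoquinone 4-(dimethyl ketal) once its free enone arm has taken up an O and a C substituent and one ketal methanol has been lost.
- Last disconnection: the 2'- and 3'-O-benzyl groups (hydrogenolysis).
- Key disconnection: O1–C8a and C4–C4a. The dearomatised A ring (the quinone monoketal) is joined to an α-methoxy β-keto ester that carries the B ring, C2, C3 and C4.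
- The keto ester comes from C-acylation of the methyl methoxyacetate enolate (future C3) with 2,3-bis(benzyloxy)benzoyl chloride (future C2); the monoketal comes from iodine(III) oxidation of 3,4-dimethoxyphenol in methanol.
- Ring order: B ring bought, A ring bought and dearomatised, pyranone (C ring) closed last with rearomatisation of the A ring in the same operation.

Key step: step 6

Remark: the target is an achiral flavone with no stereocentre, so no enantiocontrol is needed. The two transient intermediates of the key step carry stereocentres, are racemic, and lose them on aromatisation.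

**Step 1**
Reactants: 1 3,4-dimethoxyphenol
Product: 2 3,4,4-trimethoxycyclohexa-2,5-dien-1-one
Conditions: PhI(OAc)2 (1.1 equiv), MeOH, 0 °C; NaHCO3 work-up
Reagents that add atoms: methanol, CO
Why: Oxidative dearomatisation with a λ3-iodane generates a phenoxenium-type intermediate that methanol traps at the methoxy-bearing para carbon, the routine way from 4-methoxyphenols to p-quinone monoketals.

**Step 2**
Reactants: 3 2,3-dihydroxybenzoic acid
Product: 4 benzyl 2,3-bis(benzyloxy)benzoate
Conditions: BnBr (3.3 equiv), K2CO3, DMF, 60 °C
Reagents that add atoms: benzyl bromide, BrCc1ccccc1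
Why: Williamson etherification of both phenoxides and SN2 alkylation of the carboxylate with excess benzyl bromide should give the fully benzylated compound, warming being included because the hydrogen-bonded 2-hydroxyl reacts last.

**Step 3**
Reactants: 4 benzyl 2,3-bis(benzyloxy)benzoate
Product: 5 2,3-bis(benzyloxy)benzoic acid
Conditions: KOH, THF/MeOH/H2O, 65 °C; then 1 M HCl
Reagents that add atoms: potassium hydroxide, [K+].[OH-]
Why: Saponification (BAc2 ester hydrolysis) cleaves only the benzyl ester, since aryl benzyl ethers are inert to aqueous hydroxide.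

**Step 4**
Reactants: 5 2,3-bis(benzyloxy)benzoic acid
Product: 6 2,3-bis(benzyloxy)benzoyl chloride
Conditions: (COCl)2, cat. DMF, CH2Cl2, 0 → 23 °C; concentrated and used crude
Reagents that add atoms: oxalyl chloride, O=C(Cl)C(=O)Cl
Why: Acid chloride formation through the Vilsmeier-type chloroiminium species from oxalyl chloride and catalytic DMF runs at or below room temperature, where aryl benzyl ethers are stable.

**Step 5**
Reactants: 6 2,3-bis(benzyloxy)benzoyl chloride; 7 methyl methoxyacetate
Product: 8 methyl 3-[2,3-bis(benzyloxy)phenyl]-2-methoxy-3-oxopropanoate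
Conditions: 7 (2.2 equiv), LiHMDS (2.2 equiv), THF, −78 °C; then 6, −78 → −40 °C; sat. aq. NH4Cl
Reagents that add atoms: none
Why: Crossed Claisen condensation by C-acylation of a preformed lithium ester enolate with a non-enolisable aroyl chloride, in which the second equivalent of enolate deprotonates the more acidic β-keto ester as it forms and so protects it from a second acylation.

**Step 6**
Reactants: 8 methyl 3-[2,3-bis(benzyloxy)phenyl]-2-methoxy-3-oxopropanoate; 2 3,4,4-trimethoxycyclohexa-2,5-dien-1-one
Product: 11 2-[2,3-bis(benzyloxy)phenyl]-5-hydroxy-3,7,8-trimethoxy-4H-chromen-4-one, via oxa-Michael adduct 9 (not isolated), via bicyclic ketal dione 10 (not isolated)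
Conditions: 2 (1.5 equiv), Cs2CO3 (1.2 equiv), 4 Å MS, DMSO, 23 → 50 °C; then HCl in MeOH, 23 °C
Reagents that add atoms: none
Why: Proposed new method: the caesium enolate of 8 is expected to add through its ketone oxygen to C5 of dienone 2 (the unsubstituted enone β-carbon, future C8a) to give 9, whose cyclohexenone enolate carbon C6 (future C4a) attacks the neighbouring methyl ester in a Dieckmann-type acyl substitution that expels methoxide and leaves the doubly stabilised 1,3-diketonate of 10, and the acid quench then ionises the C8 ketal, removes the C8a proton and lets the ring tautomerise to the 5-hydroxy-8-methoxy arene with loss of methanol and without any redox step. The closest known reaction type is the base-mediated Michael–Dieckmann annulation of stabilised carbanions with p-quinone monoketals followed by aromatising loss of methanol (Hauser–Kraus type), the difference being that the Michael donor atom here is oxygen and not carbon. The only ring closed is the pyranone, in a 6-exo-trig closure of the enolate carbon on the ester C=O, which needs the new enol-ether oxygen and the ester cis on the C2=C3 bond, the geometry that the U-shaped chelated enolate delivers. No stereocentre is kept, since the racemic C4a and C8a centres of 9 and 10 are erased on aromatisation. The step needs O- over C-attack of the ambident enolate and attack at C5 over C3 of 2: the α-carbon is fully substituted (OMe, aroyl, ester) and would have to bond next to the quaternary ketal carbon, both conjugate additions are reversible under these conditions while only the O-adduct can drain into the irreversible acylation, and the C3 methoxyl makes the other enone arm a less electrophilic and more hindered vinylogous ester. The coupling has to be run under base and acid added only afterwards, because acid activation of a quinone monoketal steers nucleophiles to the carbon α to the carbonyl and would give the wrong connectivity.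

**Step 7**
Reactants: 11 2-[2,3-bis(benzyloxy)phenyl]-5-hydroxy-3,7,8-trimethoxy-4H-chromen-4-one
Product: 12 5,2',3'-trihydroxy-3,7,8-trimethoxyflavone
Conditions: H2 (1 atm), 10% Pd/C, EtOAc/MeOH, 23 °C; filtration under argon
Reagents that add atoms: none
Why: Palladium-catalysed hydrogenolysis of the two benzylic C–O bonds under one atmosphere of hydrogen should leave the aryl methyl ethers and the tetrasubstituted, vinylogous-ester C2=C3 bond of the chromone untouched, as is usual for benzyl-protected flavones.

**Compound list**
1 | 3,4-dimethoxyphenol | COc1ccc(O)cc1OC | starting material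
2 | 3,4,4-trimethoxycyclohexa-2,5-dien-1-one | COC1=CC(=O)C=CC1(OC)OC | intermediate
3 | 2,3-dihydroxybenzoic acid | O=C(O)c1cccc(O)c1O | starting material
4 | benzyl 2,3-bis(benzyloxy)benzoate | O=C(OCc1ccccc1)c1cccc(OCc2ccccc2)c1OCc1ccccc1 | intermediate
5 | 2,3-bis(benzyloxy)benzoic acid | O=C(O)c1cccc(OCc2ccccc2)c1OCc1ccccc1 | intermediate
6 | 2,3-bis(benzyloxy)benzoyl chloride | O=C(Cl)c1cccc(OCc2ccccc2)c1OCc1ccccc1 | intermediate
7 | methyl methoxyacetate | COCC(=O)OC | starting material
8 | methyl 3-[2,3-bis(benzyloxy)phenyl]-2-methoxy-3-oxopropanoate (racemic, enolisable α-carbon) | COC(C(=O)OC)C(=O)c1cccc(OCc2ccccc2)c1OCc1ccccc1 | intermediate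
9 | methyl (2E)-3-[2,3-bis(benzyloxy)phenyl]-2-methoxy-3-[(2,2,3-trimethoxy-5-oxocyclohex-3-en-1-yl)oxy]prop-2-enoate (ring oxygen cis to the ester; racemic; present in the flask partly as its enolate) | COC(=O)/C(OC)=C(\OC1CC(=O)C=C(OC)C1(OC)OC)c1cccc(OCc2ccccc2)c1OCc1ccccc1 | intermediate (not isolated)
10 | 2-[2,3-bis(benzyloxy)phenyl]-3,7,8,8-tetramethoxy-8,8a-dihydro-4H-chromene-4,5(4aH)-dione (racemic; present as its caesium 1,3-diketonate) | COC1=CC(=O)C2C(=O)C(OC)=C(c3cccc(OCc4ccccc4)c3OCc3ccccc3)OC2C1(OC)OC | intermediate (not isolated)
11 | 2-[2,3-bis(benzyloxy)phenyl]-5-hydroxy-3,7,8-trimethoxy-4H-chromen-4-one | COc1cc(O)c2c(=O)c(OC)c(-c3cccc(OCc4ccccc4)c3OCc3ccccc3)oc2c1OC | intermediate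
12 | 5,2',3'-trihydroxy-3,7,8-trimethoxyflavone [2-(2,3-dihydroxyphenyl)-5-hydroxy-3,7,8-trimethoxy-4H-chromen-4-one] | COc1cc(O)c2c(=O)c(OC)c(-c3cccc(O)c3O)oc2c1OC | target

**Step count**
Total steps: 7. Longest linear sequence: 6 steps (3 → 4 → 5 → 6 → 8 → 11 → 12); the monoketal 2 is made in one step in parallel.

**Steps most likely to fail**

(a) Step 6, the proposed new annulation. The oxa-Michael addition may not compete: the enolate may react at carbon and that adduct aromatise on the acid quench, the enolate may exchange the C3 methoxyl of 2 by addition–elimination, or the acylation may be too slow from the small equilibrium amount of the O-adduct. The fallback is the classical Baker–Venkataraman flavone synthesis, all known chemistry. It sets out from 6 and comes back at 12. Commercial 1,2,3,5-tetramethoxybenzene is acylated with methoxyacetyl chloride and AlCl3 (Friedel–Crafts); the methoxyl ortho to the new ketone and buttressed by a second methoxyl is cleaved by the Lewis acid (completed with BCl3 at low temperature if needed). This should give 1-(2-hydroxy-3,4,6-trimethoxyphenyl)-2-methoxyethan-1-one F1. Esterification of F1 with 6 (pyridine, DMAP) gives 3,5,6-trimethoxy-2-(methoxyacetyl)phenyl 2,3-bis(benzyloxy)benzoate F2. Base-induced O→C acyl transfer (LiHMDS, THF, −78 → 0 °C) gives 1-[2,3-bis(benzyloxy)phenyl]-3-(2-hydroxy-3,4,6-trimethoxyphenyl)-2-methoxypropane-1,3-dione F3. Acid cyclodehydration (TsOH, toluene, or AcOH with cat. H2SO4) gives 2-[2,3-bis(benzyloxy)phenyl]-3,5,7,8-tetramethoxy-4H-chromen-4-one F4. BCl3 (CH2Cl2, −78 → 0 °C) then cleaves the carbonyl-chelated 5-methoxyl and both benzyl ethers and gives 12.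

(b) Step 5, the Claisen acylation. Self-condensation of the methoxyacetate enolate, O-acylation or a second acylation may outrun C-acylation by the hindered ortho-substituted acid chloride. The fallback is an aldol addition followed by oxidation. It sets out from 7 and comes back at 8. Commercial 2,3-dihydroxybenzaldehyde is benzylated (BnBr, K2CO3, DMF) to 2,3-bis(benzyloxy)benzaldehyde F5. Addition of the lithium enolate of 7 (LDA, THF, −78 °C) gives methyl 3-[2,3-bis(benzyloxy)phenyl]-3-hydroxy-2-methoxypropanoate F6 as a diastereomer mixture of no consequence. Dess–Martin oxidation of the secondary alcohol gives 8.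

(c) Step 7, the hydrogenolysis. Slow cleavage of the hindered 2'-benzyl ether may force long exposure, during which the chromone C2=C3 bond is reduced or the freed catechol is oxidised by air on the catalyst. The fallback changes the protecting group to acid-labile methoxymethyl ethers, so that no reductive step is needed. It sets out from 7 (and uses 2) and comes back at 12. Commercial 2,3-dihydroxybenzaldehyde with MOMCl and i-Pr2NEt gives 2,3-bis(methoxymethoxy)benzaldehyde F7. Aldol addition of the lithium enolate of 7 gives methyl 3-[2,3-bis(methoxymethoxy)phenyl]-3-hydroxy-2-methoxypropanoate F8. Dess–Martin oxidation gives methyl 3-[2,3-bis(methoxymethoxy)phenyl]-2-methoxy-3-oxopropanoate F9. Annulation with 2 under the conditions of step 6 should pass through the MOM-protected oxa-Michael adduct F10 and the MOM-protected bicyclic ketal dione F11 to 2-[2,3-bis(methoxymethoxy)phenyl]-5-hydroxy-3,7,8-trimethoxy-4H-chromen-4-one F12. Holding the acidic methanol of the aromatisation at 50 °C removes both MOM groups and gives 12.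

**Further compounds**
F1 | step 6 | 1-(2-hydroxy-3,4,6-trimethoxyphenyl)-2-methoxyethan-1-one | COCC(=O)c1c(O)c(OC)c(OC)cc1OC
F2 | step 6 | 3,5,6-trimethoxy-2-(methoxyacetyl)phenyl 2,3-bis(benzyloxy)benzoate | COCC(=O)c1c(OC(=O)c2cccc(OCc3ccccc3)c2OCc2ccccc2)c(OC)c(OC)cc1OC
F3 | step 6 | 1-[2,3-bis(benzyloxy)phenyl]-3-(2-hydroxy-3,4,6-trimethoxyphenyl)-2-methoxypropane-1,3-dione | COC(C(=O)c1cccc(OCc2ccccc2)c1OCc1ccccc1)C(=O)c1c(O)c(OC)c(OC)cc1OC
F4 | step 6 | 2-[2,3-bis(benzyloxy)phenyl]-3,5,7,8-tetramethoxy-4H-chromen-4-one | COc1cc(OC)c2c(=O)c(OC)c(-c3cccc(OCc4ccccc4)c3OCc3ccccc3)oc2c1OC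
F5 | step 5 | 2,3-bis(benzyloxy)benzaldehyde | O=Cc1cccc(OCc2ccccc2)c1OCc1ccccc1
F6 | step 5 | methyl 3-[2,3-bis(benzyloxy)phenyl]-3-hydroxy-2-methoxypropanoate (racemic diastereomer mixture) | COC(C(=O)OC)C(O)c1cccc(OCc2ccccc2)c1OCc1ccccc1
F7 | step 7 | 2,3-bis(methoxymethoxy)benzaldehyde | COCOc1cccc(C=O)c1OCOC
F8 | step 7 | methyl 3-[2,3-bis(methoxymethoxy)phenyl]-3-hydroxy-2-methoxypropanoate (racemic diastereomer mixture) | COCOc1cccc(C(O)C(OC)C(=O)OC)c1OCOC
F9 | step 7 | methyl 3-[2,3-bis(methoxymethoxy)phenyl]-2-methoxy-3-oxopropanoate | COCOc1cccc(C(=O)C(OC)C(=O)OC)c1OCOC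
F10 | step 7 | methyl (2E)-3-[2,3-bis(methoxymethoxy)phenyl]-2-methoxy-3-[(2,2,3-trimethoxy-5-oxocyclohex-3-en-1-yl)oxy]prop-2-enoate (racemic) | COC(=O)/C(OC)=C(\OC1CC(=O)C=C(OC)C1(OC)OC)c1cccc(OCOC)c1OCOC
F11 | step 7 | 2-[2,3-bis(methoxymethoxy)phenyl]-3,7,8,8-tetramethoxy-8,8a-dihydro-4H-chromene-4,5(4aH)-dione (racemic) | COCOc1cccc(C2=C(OC)C(=O)C3C(=O)C=C(OC)C(OC)(OC)C3O2)c1OCOC
F12 | step 7 | 2-[2,3-bis(methoxymethoxy)phenyl]-5-hydroxy-3,7,8-trimethoxy-4H-chromen-4-one | COCOc1cccc(-c2oc3c(OC)c(OC)cc(O)c3c(=O)c2OC)c1OCOC
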